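The target's decalin (ring A: C1–C5, C10; ring B: C5–C10) is opened across the C5–C10 fusion bond to a ten-membered germacradienol, which is then cut at C6–C7. The key step exploits the fact that the vicinal pair C6 (oxygenated) and C7 (isopropyl-bearing) of ring B maps onto the allylic carbon C1 and the distal alkene carbon C10 of a farnesyl chain. A sesquiterpene synthase converts acyclic, achiral (2E,6E)-farnesyl diphosphate in one operation into (6R,7S)-6-hydroxygermacra-1(10),4-diene, making the C6–C7 bond, the ten-membered ring, the C6–O bond and both stereocentres. Transannular closure, benzoylation, α-epoxidation and trans-diaxial hydrolysis complete the target.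

Key step: step 3

Remarks on the chemistry:
- Eudesmane/germacrane numbering is used throughout: C4 and C10 carry the methyl groups, C6 the benzoate oxygen, C7 the isopropyl group. β is the face of the C10 methyl group.
- In this numbering the target is 6β-benzoyloxy-eudesmane-3α,4β-diol with 5α-H and 7β-isopropyl, (3R,4R,5S,6R,7S,10S). Ring A is the six-membered ring C10–C1–C2–C3–C4–C5.
- The key-step precursor 3 and product 4 match the target atom for atom: C6 and C7 of 4, (6R,7S) as drawn, become C6 and C7 of 9 without change.
- Compound 3 is drawn as the free acid; it is assumed to be made, stored and used as its ammonium salt.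

**Step 1**
Reactants: 1 (2E,6E)-farnesol
Product: 2 (2E,6E)-farnesyl bromide
Conditions: PBr3, Et2O, −10 to 0 °C
Reagents that add atoms: phosphorus tribromide, BrP(Br)Br
Why: SN2-type bromination of a primary allylic alcohol with PBr3 at low temperature, which should keep both E alkenes and avoid allylic transposition.

**Step 2**
Reactants: 2 (2E,6E)-farnesyl bromide
Product: 3 (2E,6E)-farnesyl diphosphate
Conditions: (n-Bu4N)3HP2O7, MeCN, rt; then sulfonic acid cation-exchange resin (NH4+ form), aq. NH4HCO3/i-PrOH
Reagents that add atoms: tris(tetrabutylammonium) hydrogen diphosphate, CCCC[N+](CCCC)(CCCC)CCCC.CCCC[N+](CCCC)(CCCC)CCCC.CCCC[N+](CCCC)(CCCC)CCCC.OP(=O)([O-])OP(=O)([O-])[O-]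
Why: SN2 displacement of the allylic bromide by the diphosphate anion in acetonitrile, the standard preparation of prenyl diphosphates, followed by cation exchange to the water-soluble ammonium salt.

**Step 3**
Reactants: 3 (2E,6E)-farnesyl diphosphate
Product: 4 (6R,7S)-6β-hydroxygermacra-1(10)E,4E-diene (kunzeaol)
Conditions: kunzeaol synthase (recombinant, His-tagged, gene from Thapsia garganica), MgCl2, HEPES pH 7.5, DTT, pentane overlay, 30 °C
Reagents that add atoms: water, O
Why: Terpene-synthase cyclisation of the germacrene D type: magnesium-ion-assisted ionisation of the allylic diphosphate gives the (2E,6E)-farnesyl cation, C10 of the distal alkene bonds to C1 (target C7–C6) with the charge moving to C11, a 1,3-hydride shift from C1 to C11 creates the isopropyl group and an allylic cation over C1–C3 (target C6–C4), and bound water adds at C1 (target C6). The closest known reaction type is the diphosphate-ionising sesquiterpene synthase reaction itself, and enzymes that make this germacradienol from 3 are known. The ten-membered ring closes by 1,10-closure, that is, Markovnikov attack of the C10=C11 alkene through C10 (exo with respect to that alkene) on the terminus of the allyl cation, with both ring alkenes staying E. C7 is set by the fold in which the active site holds the chain, which exposes one face of C10=C11 to C1, and C6 is set by the position of the water molecule on one face of the allylic cation after the hydride shift (catalyst control in both cases, since the substrate is achiral). The step needs 1,10-closure over 1,6- and 1,11-closure, hydride shift over proton loss, and water capture at C6 and not at C4; the E geometry of C2=C3 in 3 blocks direct six-ring closure and the trisubstituted distal alkene directs bonding to C10, while the remaining choices rest on the enzyme pocket.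

**Step 4**
Reactants: 4 (6R,7S)-6β-hydroxygermacra-1(10)E,4E-diene
Product: 5 eudesm-3-en-6β-ol (5α-H, 7β-isopropyl, 10β-methyl)
Conditions: CSA (cat.), CH2Cl2, 0 °C
Reagents that add atoms: none
Why: Acid-catalysed transannular cation–olefin cyclisation of a germacra-1(10),4-diene to a eudesmane, an isomerisation (C15H26O on both sides) in which protonation at C1 and bonding of C5 to C10 through the chair–chair (crown) conformer with pseudo-equatorial isopropyl should set the trans ring fusion (10β-CH3, 5α-H) relative to C7, loss of H3 from the C4 cation gives the trisubstituted C3=C4 alkene of six-membered ring A, and the C6 carbinol is not touched.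

**Step 5**
Reactants: 5 eudesm-3-en-6β-ol; 6 benzoyl chloride
Product: 7 6β-benzoyloxyeudesm-3-ene
Conditions: BzCl, DMAP, pyridine, 50 °C
Reagents that add atoms: benzoyl chloride (compound 6), O=C(Cl)c1ccccc1
Why: DMAP-catalysed acylation of the only hydroxyl group, run warm because the alcohol is axial and hindered; the C6–O bond is not broken, so C6 keeps its configuration.

**Step 6**
Reactants: 7 6β-benzoyloxyeudesm-3-ene
Product: 8 6β-benzoyloxy-3α,4α-epoxyeudesmane
Conditions: DMDO, acetone, 0 °C
Reagents that add atoms: dimethyldioxirane, CC1(C)OO1
Why: Dioxirane epoxidation of the trisubstituted alkene under neutral conditions; the β face is screened by the axial C10 methyl group and the axial 6β-benzoate, so oxygen should be delivered to the α face, setting C3 and C4 by substrate control.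

**Step 7**
Reactants: 8 6β-benzoyloxy-3α,4α-epoxyeudesmane
Product: 9 6β-benzoyloxyeudesmane-3α,4β-diol (target)
Conditions: HClO4 (cat.), THF/H2O, 0 °C to rt
Reagents that add atoms: water, O
Why: Acid-catalysed epoxide hydrolysis in which the protonated epoxide opens in the trans-diaxial sense (Fürst–Plattner rule) with water entering at the tertiary, cation-stabilising C4 from the β face (inversion, giving 4β-OH and 4α-CH3) while C3 keeps its α oxygen, and the benzoate is stable to dilute aqueous acid.

**Compound list**
1 | (2E,6E)-farnesol | CC(C)=CCC/C(C)=C/CC/C(C)=C/CO | starting material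
2 | (2E,6E)-farnesyl bromide | CC(C)=CCC/C(C)=C/CC/C(C)=C/CBr | intermediate
3 | (2E,6E)-farnesyl diphosphate (drawn as free acid, used as ammonium salt) | CC(C)=CCC/C(C)=C/CC/C(C)=C/COP(=O)(O)OP(=O)(O)O | intermediate
4 | (6R,7S)-6β-hydroxygermacra-1(10)E,4E-diene (kunzeaol) | CC(C)[C@@H]1CC/C(C)=C/CC/C(C)=C/[C@@H]1O | intermediate
5 | eudesm-3-en-6β-ol (5α-H, 7β-isopropyl, 10β-methyl, axial OH, six-membered ring A with C3=C4) | CC(C)[C@@H]1CC[C@@]2(C)CCC=C(C)[C@@H]2[C@@H]1O | intermediate
6 | benzoyl chloride | O=C(Cl)c1ccccc1 | starting material
7 | 6β-benzoyloxyeudesm-3-ene | CC(C)[C@@H]1CC[C@@]2(C)CCC=C(C)[C@@H]2[C@@H]1OC(=O)c1ccccc1 | intermediate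
8 | 6β-benzoyloxy-3α,4α-epoxyeudesmane (epoxide oxygen α, C4 methyl β) | CC(C)[C@@H]1CC[C@@]2(C)CC[C@H]3O[C@@]3(C)[C@@H]2[C@@H]1OC(=O)c1ccccc1 | intermediate
9 | 6β-benzoyloxyeudesmane-3α,4β-diol, (3R,4R,5S,6R,7S,10S) | CC(C)[C@@H]1CC[C@@]2(C)CC[C@@H](O)[C@](C)(O)[C@@H]2[C@@H]1OC(=O)c1ccccc1 | target

Total step count: 7. Longest linear sequence: 7 steps (1 to 9; benzoyl chloride 6 enters in step 5).

**Steps most likely to fail**

Step 4. After ring closure the C4 cation may lose its proton from C15 or C5 instead of C3, giving the wrong alkene position, and the allylic C6–O bond of 4 may ionise before the ring closes. The fallback sets out from 4 and comes back at 5. The ring is closed under the mildest conditions that still work (pyridinium tosylate or silica gel, low temperature). The alkene mixture, which in this case would be rich in the exocyclic isomer 6β-hydroxyeudesm-4(15)-ene F1, is not separated. It is treated with a cobalt hydride catalyst: Co(salen)Cl (chloro[N,N'-bis(3,5-di-tert-butylsalicylidene)-1,2-cyclohexanediaminato]cobalt, trivalent cobalt), catalytic PhSiH3, benzene, rt. Hydrogen-atom transfer to the 1,1-disubstituted alkene should give the tertiary C4 radical, and abstraction of hydrogen from the less hindered C3 moves the double bond one position into ring A to give 5. The trisubstituted alkene of 5 is a poor acceptor and should not move further.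

Step 3. Conversion on a preparative scale may stall through slow product release or loss of enzyme activity, and the germacradienol may be lost during isolation by thermal Cope rearrangement or premature acid-promoted ring closure. The fallback sets out from 3, now generated inside the cell in place of steps 1 and 2, and comes back at 4. The same synthase gene is expressed in Saccharomyces cerevisiae with an up-regulated mevalonate pathway (truncated HMG-CoA reductase overexpressed, squalene synthase down-regulated). Glucose fed-batch fermentation under a dodecane overlay should deliver 4 continuously into the organic layer, from which it is taken cold onto neutral alumina and then directly into step 4.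

Step 7. The syn-axial benzoate may take part in the opening and end up on O4 (acyl transfer), or the developing C4 cation may lose a C15 proton to give an allylic alcohol instead of the diol. The fallback sets out from 5 and comes back at 9. Hydroxyl-directed epoxidation of 5 with VO(acac)2 and t-BuOOH in toluene should deliver oxygen from the axial 6β-hydroxyl to the β face and give 3β,4β-epoxyeudesman-6β-ol F2. Benzoylation as in step 5 gives 6β-benzoyloxy-3β,4β-epoxyeudesmane F3. Aqueous HClO4 in THF should then open this epoxide in the trans-diaxial sense by attack of water on the secondary C3 from the open α face, where the β-face benzoate cannot participate and C4 keeps its β oxygen, giving 9.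

**Further compounds**
F1 | step 4 | 6β-hydroxyeudesm-4(15)-ene (5α-H, 7β-isopropyl, 10β-methyl) | CC(C)[C@@H]1CC[C@@]2(C)CCCC(=C)[C@@H]2[C@@H]1O
F0 | step 3 | none | none
F2 | step 7 | 3β,4β-epoxyeudesman-6β-ol | CC(C)[C@@H]1CC[C@@]2(C)CC[C@@H]3O[C@]3(C)[C@@H]2[C@@H]1O
F3 | step 7 | 6β-benzoyloxy-3β,4β-epoxyeudesmane | CC(C)[C@@H]1CC[C@@]2(C)CC[C@@H]3O[C@]3(C)[C@@H]2[C@@H]1OC(=O)c1ccccc1
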